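**Strategy**

The route rests on disconnecting the C2–C3 bond of the oxolane. Because oxolane C2 carries its methyl cis, and its ketone-bearing CH2 trans, to the γ-lactone ring on C5, the methyl can serve as the exocyclic carbon of a cis-selective 5-exo radical closure. A primary C3 radical adds to the oxygen-bearing carbon of a β-alkoxyvinyl sulfone, closing the oxolane and setting the quaternary C2 in one operation; the sulfonylmethyl group is later reduced to the methyl. The precursor is an iodide whose (R)-carbinol oxygen, flanked by the preformed (S)-lactone, carries the vinyl sulfone with a silyloxyethyl arm, the future ketone side chain.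

Key step: step 13

Remark: 18–20 are drawn as the E enol ethers expected under equilibrating base; a Z component is equally usable because the alkene geometry is erased in step 13, and 35 is carried as both carbinol epimers because step 23 removes that centre.

**Route**

Step 1
Reactants: 1 propane-1,3-diol
Product: 2 3-[(4-methoxybenzyl)oxy]propan-1-ol
Conditions: NaH (1 equiv), 1 (3 equiv), THF/DMF, 0 °C; PMBCl (1 equiv), Bu4NI (cat.), rt
Reagents that add atoms: 4-methoxybenzyl chloride, COc1ccc(CCl)cc1
Why: Williamson etherification; the excess of the symmetrical diol should hold the reaction at mono-alkylation.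

Step 2
Reactants: 2 3-[(4-methoxybenzyl)oxy]propan-1-ol
Product: 3 3-[(4-methoxybenzyl)oxy]propanal
Conditions: TEMPO (10 mol %), PhI(OAc)2, CH2Cl2, rt
Reagents that add atoms: none
Why: TEMPO/oxoammonium oxidation stops at the aldehyde under non-basic conditions, so the β-alkoxy aldehyde is not exposed to elimination and the PMB ether is untouched.

Step 3
Reactants: 3 3-[(4-methoxybenzyl)oxy]propanal; 4 isopropenylmagnesium bromide
Product: 5 (±)-5-[(4-methoxybenzyl)oxy]-2-methylpent-1-en-3-ol
Conditions: THF, −78 → 0 °C; aqueous work-up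
Reagents that add atoms: none
Why: Grignard 1,2-addition to the aldehyde; the carbinol forms racemic, which is immaterial because this centre is consumed in step 4.

Step 4
Reactants: 5 (±)-5-[(4-methoxybenzyl)oxy]-2-methylpent-1-en-3-ol; 6 triethyl orthoacetate
Product: 8 ethyl (4E)-7-[(4-methoxybenzyl)oxy]-4-methylhept-4-enoate, via ketene acetal 7 (not isolated)
Conditions: 6 (6 equiv), EtCO2H (cat.), 140 °C, EtOH distilled off
Reagents that add atoms: none
Why: Johnson–Claisen rearrangement; the chair transition state with the CH2CH2OPMB group equatorial should give the E-trisubstituted alkene while the racemic carbinol centre is destroyed.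

Step 5
Reactants: 8 ethyl (4E)-7-[(4-methoxybenzyl)oxy]-4-methylhept-4-enoate
Product: 9 ethyl 3-[(2R,3R)-3-{2-[(4-methoxybenzyl)oxy]ethyl}-2-methyloxiran-2-yl]propanoate
Conditions: D-fructose-derived Shi ketone (0.3 equiv), Oxone, K2CO3, Bu4NHSO4 (cat.), MeCN–DMM/aq. borate–EDTA buffer (pH 10.5), 0 °C
Reagents that add atoms: potassium peroxymonosulfate (Oxone), [K+].[O-]S(=O)(=O)OO
Why: Shi asymmetric epoxidation; the chiral dioxirane attacks the only alkene, an E-trisubstituted one, through the spiro transition state, which for this substitution pattern should set both oxirane carbons as R.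

Step 6
Reactants: 9 ethyl 3-[(2R,3R)-3-{2-[(4-methoxybenzyl)oxy]ethyl}-2-methyloxiran-2-yl]propanoate
Product: 11 (5S)-5-{(1R)-1-hydroxy-3-[(4-methoxybenzyl)oxy]propyl}-5-methyloxolan-2-one, via epoxy acid 10 (not isolated)
Conditions: LiOH, THF–H2O, rt; aq. HCl to pH 3; CSA (cat.), CH2Cl2, rt
Reagents that add atoms: lithium hydroxide, [Li+].[OH-]
Why: Saponification followed by epoxy-acid lactonisation; the carboxyl group opens the oxirane 5-exo at the tertiary carbon with inversion (giving the 5S lactone carbon) while the secondary C–O bond is retained as the (1R)-carbinol.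

Step 7
Reactants: 12 but-3-yn-1-ol
Product: 13 tert-butyl(but-3-yn-1-yloxy)dimethylsilane
Conditions: TBSCl, imidazole, CH2Cl2, rt
Reagents that add atoms: tert-butyldimethylsilyl chloride, CC(C)(C)[Si](C)(C)Cl
Why: Standard silylation of a primary alcohol; the terminal alkyne is inert.

Step 8
Reactants: 13 tert-butyl(but-3-yn-1-yloxy)dimethylsilane
Product: 15 tert-butyldimethyl{[4-(phenylsulfanyl)but-3-yn-1-yl]oxy}silane, via lithium acetylide 14 (not isolated)
Conditions: n-BuLi, THF, −78 °C; PhSSPh, −78 °C → rt; aq. NH4Cl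
Reagents that add atoms: diphenyl disulfide, c1ccc(SSc2ccccc2)cc1
Why: Sulfenylation of a lithium acetylide by attack on the S–S bond of the disulfide; the silyl ether tolerates the base at low temperature.

Step 9
Reactants: 15 tert-butyldimethyl{[4-(phenylsulfanyl)but-3-yn-1-yl]oxy}silane
Product: 17 tert-butyldimethyl{[4-(phenylsulfonyl)but-3-yn-1-yl]oxy}silane, via alkynyl sulfoxide 16 (not isolated)
Conditions: mCPBA (2.2 equiv), CH2Cl2, 0 °C → rt
Reagents that add atoms: 3-chloroperoxybenzoic acid, OOC(=O)c1cccc(Cl)c1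
Why: Two-fold peracid S-oxidation of the sulfide to the sulfone; the alkyne becomes electron-poor and is not epoxidised, and the silyl ether is inert.

Step 10
Reactants: 11 (5S)-5-{(1R)-1-hydroxy-3-[(4-methoxybenzyl)oxy]propyl}-5-methyloxolan-2-one; 17 tert-butyldimethyl{[4-(phenylsulfonyl)but-3-yn-1-yl]oxy}silane
Product: 18 (5S)-5-[(1R)-1-{[(1E)-4-[(tert-butyldimethylsilyl)oxy]-1-(phenylsulfonyl)but-1-en-2-yl]oxy}-3-[(4-methoxybenzyl)oxy]propyl]-5-methyloxolan-2-one
Conditions: NaH (0.2 equiv), THF, 0 °C; 17 (1.3 equiv), 0 °C → rt; AcOH quench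
Reagents that add atoms: none
Why: Base-catalysed oxa-Michael addition of the secondary alkoxide to the acetylenic sulfone at the carbon β to sulfur; catalytic base lets the vinyl anion be protonated by further alcohol and should equilibrate the push–pull enol ether to the E isomer, with the carbinol and lactone centres untouched.

Step 11
Reactants: 18 (PMB ether from step 10)
Product: 19 (5S)-5-[(1R)-1-{[(1E)-4-[(tert-butyldimethylsilyl)oxy]-1-(phenylsulfonyl)but-1-en-2-yl]oxy}-3-hydroxypropyl]-5-methyloxolan-2-one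
Conditions: DDQ, CH2Cl2–pH 7 buffer, 0 °C → rt
Reagents that add atoms: none
Why: Oxidative cleavage of the PMB ether by DDQ; the sulfonyl-substituted enol ether is too electron-poor to be oxidised and the silyl ether is inert.

Step 12
Reactants: 19 (primary alcohol from step 11)
Product: 20 (5S)-5-[(1R)-1-{[(1E)-4-[(tert-butyldimethylsilyl)oxy]-1-(phenylsulfonyl)but-1-en-2-yl]oxy}-3-iodopropyl]-5-methyloxolan-2-one
Conditions: I2, PPh3, imidazole, CH2Cl2, 0 °C → rt
Reagents that add atoms: iodine, II
Why: Appel-type iodination; iodide displaces the alkoxyphosphonium group at the primary carbon by SN2, and the imidazole buffer protects the silyl ether.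

Step 13
Reactants: 20 (iodide from step 12)
Product: 21 (5S)-5-[(2R,5R)-5-{2-[(tert-butyldimethylsilyl)oxy]ethyl}-5-[(phenylsulfonyl)methyl]oxolan-2-yl]-5-methyloxolan-2-one
Conditions: (Me3Si)3SiH (1.3 equiv) and AIBN (0.2 equiv) added over 4 h, degassed toluene (0.01 M), 80 °C
Reagents that add atoms: none
Why: Iodine abstraction by the silyl radical gives the primary C3 radical, which adds 5-exo-trig to the oxygen-bearing, sulfone-activated alkene carbon (future C2); the resulting α-sulfonyl radical takes hydrogen from the silane and carries the chain. The closest known reaction type is the reductive 5-exo radical cyclisation of β-alkoxyacrylates and β-alkoxyvinyl sulfones to cis-2,5-disubstituted oxolanes, here applied to an acceptor carbon that also bears an alkyl group. The oxolane is closed in the 5-exo-trig mode by forming C2–C3. The new quaternary C2 is controlled by the existing C5 carbinol centre: in the chair-like transition state its lactone substituent sits pseudo-equatorial, which places the alkene terminus (the exocyclic sulfonylmethyl carbon) cis to the lactone and the silyloxyethyl arm trans, whichever alkene isomer is used. The step needs exo regioselectivity and closure faster than reduction; these should be secured by the polarity match between the nucleophilic alkyl radical and the carbon β to sulfur, by the disfavoured attack at the sulfonyl-bearing carbon, and by a slow hydrogen donor kept at low concentration.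

Step 14
Reactants: 21 (cyclised sulfone from step 13)
Product: 22 (5S)-5-[(2R,5R)-5-{2-[(tert-butyldimethylsilyl)oxy]ethyl}-5-methyloxolan-2-yl]-5-methyloxolan-2-one
Conditions: Raney Ni (W-2, washed neutral), H2 (1 atm), EtOH, 70 °C
Reagents that add atoms: none
Why: Hydrogenolytic desulfonylation on Raney nickel cleaves the C–S bond without a free carbanion, which matters because a dissolving-metal reduction would put an anion β to the ring oxygen and open the oxolane; lactone, silyl ether and all stereocentres are inert.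

Step 15
Reactants: 22 (silyl ether from step 14)
Product: 23 (5S)-5-[(2R,5R)-5-(2-hydroxyethyl)-5-methyloxolan-2-yl]-5-methyloxolan-2-one
Conditions: HF·pyridine, THF–pyridine, 0 °C → rt
Reagents that add atoms: none
Why: Fluoride-mediated desilylation under buffered, non-basic conditions that leave the lactone closed.

Step 16
Reactants: 23 (primary alcohol from step 15)
Product: 24 2-{(2R,5R)-2-methyl-5-[(2S)-2-methyl-5-oxooxolan-2-yl]oxolan-2-yl}acetaldehyde
Conditions: Dess–Martin periodinane, NaHCO3, CH2Cl2, 0 °C → rt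
Reagents that add atoms: none
Why: Dess–Martin oxidation under bicarbonate buffer gives the aldehyde without the base that could trigger β-elimination of the ring oxygen; the aldehyde is used directly.

Step 17
Reactants: 25 furan-3-carbaldehyde; 26 (triphenyl-λ5-phosphanylidene)acetaldehyde
Product: 27 (2E)-3-(furan-3-yl)prop-2-enal
Conditions: toluene, 80 °C
Reagents that add atoms: none
Why: Wittig olefination with a stabilised ylide, which reacts faster with the aromatic aldehyde than with the product enal and should give the E alkene.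

Step 18
Reactants: 27 (2E)-3-(furan-3-yl)prop-2-enal
Product: 28 3-(furan-3-yl)propanal
Conditions: Hantzsch ester (1.1 equiv), Bn2NH2+ CF3CO2− (10 mol %), THF, rt
Reagents that add atoms: none
Why: Iminium-catalysed transfer hydrogenation (organocatalytic conjugate reduction) delivers hydride only to the β-carbon of the enal, leaving furan and aldehyde intact.

Step 19
Reactants: 28 3-(furan-3-yl)propanal; 29 ethyl 2-(triphenyl-λ5-phosphanylidene)propanoate
Product: 30 ethyl (2E)-5-(furan-3-yl)-2-methylpent-2-enoate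
Conditions: CH2Cl2, rt
Reagents that add atoms: none
Why: Wittig olefination with an α-methyl stabilised ylide, which should place the ester trans to the alkyl chain and so fix the E-trisubstituted alkene of the target.

Step 20
Reactants: 30 ethyl (2E)-5-(furan-3-yl)-2-methylpent-2-enoate
Product: 31 (2E)-5-(furan-3-yl)-2-methylpent-2-en-1-ol
Conditions: DIBAL-H (2.2 equiv), CH2Cl2, −78 °C; Rochelle salt
Reagents that add atoms: none
Why: 1,2-Reduction of the enoate by an aluminium hydride gives the allylic alcohol without touching the alkene geometry or the furan.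

Step 21
Reactants: 31 (2E)-5-(furan-3-yl)-2-methylpent-2-en-1-ol
Product: 33 3-[(3E)-5-chloro-4-methylpent-3-en-1-yl]furan, via allylic mesylate 32 (not isolated)
Conditions: MsCl, s-collidine, LiCl, DMF, 0 °C
Reagents that add atoms: lithium chloride, [Li+].[Cl-]
Why: Mesylation then SN2 displacement by chloride under buffered conditions gives the primary allylic chloride without allylic transposition or acid, so alkene geometry and furan survive.

Step 22
Reactants: 24 (aldehyde from step 16); 33 3-[(3E)-5-chloro-4-methylpent-3-en-1-yl]furan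
Product: 35 (5S)-5-{(2R,5R)-5-[(4E)-7-(furan-3-yl)-2-hydroxy-4-methylhept-4-en-1-yl]-5-methyloxolan-2-yl}-5-methyloxolan-2-one (both carbinol epimers), via allylbarium chloride 34 (not isolated)
Conditions: Li, biphenyl, THF, rt; BaI2, rt; 33 (1.5 equiv), −78 °C; 24, −78 °C; aq. NH4Cl at −78 °C
Reagents that add atoms: none
Why: α-Selective carbonyl allylation with an allylbarium reagent; generated at −78 °C from reactive barium it should keep its E geometry and attack through its CH2 terminus, the aldehyde reacting far faster than the lactone, and the uncontrolled new carbinol centre is removed in step 23.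

Step 23
Reactants: 35 (homoallylic alcohol from step 22)
Product: 36 (5S)-5-{(2R,5R)-5-[(4E)-7-(furan-3-yl)-4-methyl-2-oxohept-4-en-1-yl]-5-methyloxolan-2-yl}-5-methyloxolan-2-one
Conditions: Dess–Martin periodinane, NaHCO3, CH2Cl2, 0 °C
Reagents that add atoms: none
Why: Dess–Martin oxidation under bicarbonate buffer should give the β,γ-unsaturated ketone without moving the alkene into conjugation, opening the β-alkoxy ketone or oxidising the furan.

**Compound list**

1 | propane-1,3-diol | OCCCO | starting material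
2 | 3-[(4-methoxybenzyl)oxy]propan-1-ol | COc1ccc(COCCCO)cc1 | intermediate
3 | 3-[(4-methoxybenzyl)oxy]propanal | COc1ccc(COCCC=O)cc1 | intermediate
4 | isopropenylmagnesium bromide | CC(=C)[Mg]Br | starting material
5 | (±)-5-[(4-methoxybenzyl)oxy]-2-methylpent-1-en-3-ol | COc1ccc(COCCC(O)C(C)=C)cc1 | intermediate
6 | triethyl orthoacetate | CCOC(C)(OCC)OCC | starting material
7 | (±)-1-({[3-(1-ethoxyethenyloxy)-4-methylpent-4-en-1-yl]oxy}methyl)-4-methoxybenzene (mixed ketene acetal of 5) | COc1ccc(COCCC(OC(=C)OCC)C(C)=C)cc1 | intermediate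
8 | ethyl (4E)-7-[(4-methoxybenzyl)oxy]-4-methylhept-4-enoate | CCOC(=O)CC/C(C)=C/CCOCc1ccc(OC)cc1 | intermediate
9 | ethyl 3-[(2R,3R)-3-{2-[(4-methoxybenzyl)oxy]ethyl}-2-methyloxiran-2-yl]propanoate | CCOC(=O)CC[C@@]1(C)O[C@@H]1CCOCc1ccc(OC)cc1 | intermediate
10 | 3-[(2R,3R)-3-{2-[(4-methoxybenzyl)oxy]ethyl}-2-methyloxiran-2-yl]propanoic acid | OC(=O)CC[C@@]1(C)O[C@@H]1CCOCc1ccc(OC)cc1 | intermediate
11 | (5S)-5-{(1R)-1-hydroxy-3-[(4-methoxybenzyl)oxy]propyl}-5-methyloxolan-2-one | COc1ccc(COCC[C@@H](O)[C@]2(C)CCC(=O)O2)cc1 | intermediate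
12 | but-3-yn-1-ol | C#CCCO | starting material
13 | tert-butyl(but-3-yn-1-yloxy)dimethylsilane | C#CCCO[Si](C)(C)C(C)(C)C | intermediate
14 | lithium 4-[(tert-butyldimethylsilyl)oxy]but-1-yn-1-ide | [Li]C#CCCO[Si](C)(C)C(C)(C)C | intermediate
15 | tert-butyldimethyl{[4-(phenylsulfanyl)but-3-yn-1-yl]oxy}silane | CC(C)(C)[Si](C)(C)OCCC#CSc1ccccc1 | intermediate
16 | tert-butyldimethyl{[4-(phenylsulfinyl)but-3-yn-1-yl]oxy}silane (racemic at sulfur) | CC(C)(C)[Si](C)(C)OCCC#CS(=O)c1ccccc1 | intermediate
17 | tert-butyldimethyl{[4-(phenylsulfonyl)but-3-yn-1-yl]oxy}silane | CC(C)(C)[Si](C)(C)OCCC#CS(=O)(=O)c1ccccc1 | intermediate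
18 | (5S)-5-[(1R)-1-{[(1E)-4-[(tert-butyldimethylsilyl)oxy]-1-(phenylsulfonyl)but-1-en-2-yl]oxy}-3-[(4-methoxybenzyl)oxy]propyl]-5-methyloxolan-2-one | COc1ccc(COCC[C@@H](O/C(CCO[Si](C)(C)C(C)(C)C)=C/S(=O)(=O)c2ccccc2)[C@]3(C)CCC(=O)O3)cc1 | intermediate
19 | (5S)-5-[(1R)-1-{[(1E)-4-[(tert-butyldimethylsilyl)oxy]-1-(phenylsulfonyl)but-1-en-2-yl]oxy}-3-hydroxypropyl]-5-methyloxolan-2-one | OCC[C@@H](O/C(CCO[Si](C)(C)C(C)(C)C)=C/S(=O)(=O)c1ccccc1)[C@]1(C)CCC(=O)O1 | intermediate
20 | (5S)-5-[(1R)-1-{[(1E)-4-[(tert-butyldimethylsilyl)oxy]-1-(phenylsulfonyl)but-1-en-2-yl]oxy}-3-iodopropyl]-5-methyloxolan-2-one | ICC[C@@H](O/C(CCO[Si](C)(C)C(C)(C)C)=C/S(=O)(=O)c1ccccc1)[C@]1(C)CCC(=O)O1 | intermediate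
21 | (5S)-5-[(2R,5R)-5-{2-[(tert-butyldimethylsilyl)oxy]ethyl}-5-[(phenylsulfonyl)methyl]oxolan-2-yl]-5-methyloxolan-2-one | CC(C)(C)[Si](C)(C)OCC[C@@]1(CS(=O)(=O)c2ccccc2)CC[C@H]([C@]2(C)CCC(=O)O2)O1 | intermediate
22 | (5S)-5-[(2R,5R)-5-{2-[(tert-butyldimethylsilyl)oxy]ethyl}-5-methyloxolan-2-yl]-5-methyloxolan-2-one | CC(C)(C)[Si](C)(C)OCC[C@@]1(C)CC[C@H]([C@]2(C)CCC(=O)O2)O1 | intermediate
23 | (5S)-5-[(2R,5R)-5-(2-hydroxyethyl)-5-methyloxolan-2-yl]-5-methyloxolan-2-one | OCC[C@@]1(C)CC[C@H]([C@]2(C)CCC(=O)O2)O1 | intermediate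
24 | 2-{(2R,5R)-2-methyl-5-[(2S)-2-methyl-5-oxooxolan-2-yl]oxolan-2-yl}acetaldehyde | O=CC[C@@]1(C)CC[C@H]([C@]2(C)CCC(=O)O2)O1 | intermediate
25 | furan-3-carbaldehyde | O=Cc1ccoc1 | starting material
26 | (triphenyl-λ5-phosphanylidene)acetaldehyde | O=CC=P(c1ccccc1)(c1ccccc1)c1ccccc1 | starting material
27 | (2E)-3-(furan-3-yl)prop-2-enal | O=C/C=C/c1ccoc1 | intermediate
28 | 3-(furan-3-yl)propanal | O=CCCc1ccoc1 | intermediate
29 | ethyl 2-(triphenyl-λ5-phosphanylidene)propanoate | CCOC(=O)C(C)=P(c1ccccc1)(c1ccccc1)c1ccccc1 | starting material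
30 | ethyl (2E)-5-(furan-3-yl)-2-methylpent-2-enoate | CCOC(=O)/C(C)=C/CCc1ccoc1 | intermediate
31 | (2E)-5-(furan-3-yl)-2-methylpent-2-en-1-ol | OC/C(C)=C/CCc1ccoc1 | intermediate
32 | (2E)-5-(furan-3-yl)-2-methylpent-2-en-1-yl methanesulfonate | CS(=O)(=O)OC/C(C)=C/CCc1ccoc1 | intermediate
33 | 3-[(3E)-5-chloro-4-methylpent-3-en-1-yl]furan | ClC/C(C)=C/CCc1ccoc1 | intermediate
34 | [(2E)-5-(furan-3-yl)-2-methylpent-2-en-1-yl]barium chloride | Cl[Ba]C/C(C)=C/CCc1ccoc1 | intermediate
35 | (5S)-5-{(2R,5R)-5-[(4E)-7-(furan-3-yl)-2-hydroxy-4-methylhept-4-en-1-yl]-5-methyloxolan-2-yl}-5-methyloxolan-2-one (both carbinol epimers) | C/C(=C\CCc1ccoc1)CC(O)C[C@@]1(C)CC[C@H]([C@]2(C)CCC(=O)O2)O1 | intermediate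
36 | (5S)-5-{(2R,5R)-5-[(4E)-7-(furan-3-yl)-4-methyl-2-oxohept-4-en-1-yl]-5-methyloxolan-2-yl}-5-methyloxolan-2-one | C/C(=C\CCc1ccoc1)CC(=O)C[C@@]1(C)CC[C@H]([C@]2(C)CCC(=O)O2)O1 | target

**Step count and risk**

Total step count: 23. Longest linear sequence: 15 steps (1–6, 10–16, 22, 23, from propane-1,3-diol).

Steps most likely to fail:

1. Step 13. The primary radical may be reduced before it adds to the fully substituted acceptor carbon, it may close 6-endo, or the chair/boat discrimination may be too small for useful facial selectivity at C2. The fallback forms the O–C2 bond instead of C2–C3; it sets out from 11 and returns at 24, which also by-passes steps 10–16. DDQ in wet CH2Cl2 would free the primary hydroxyl of 11 to give (5S)-5-[(1R)-1,3-dihydroxypropyl]-5-methyloxolan-2-one F1. Selective Appel iodination of the primary hydroxyl (I2, PPh3, imidazole, 0 °C) would give (5S)-5-[(1R)-1-hydroxy-3-iodopropyl]-5-methyloxolan-2-one F2. Iron-catalysed sp3–sp2 coupling with isopropenylmagnesium bromide 4 (Fe(acac)3, TMEDA, THF, −20 °C, the first equivalent acting as base) would give (5S)-5-[(1R)-1-hydroxy-4-methylpent-4-en-1-yl]-5-methyloxolan-2-one F3. Cobalt-catalysed aerobic oxidative cyclisation of this alkenol (Mukaiyama type; Co(II) bis-diketonate-type catalyst, O2, t-BuOOH, i-PrOH, 55 °C) is known to close oxolanes with the new hydroxymethyl group trans to the existing substituent, and should give (5S)-5-[(2R,5R)-5-(hydroxymethyl)-5-methyloxolan-2-yl]-5-methyloxolan-2-one F4 with the methyl cis to the lactone. Dess–Martin oxidation would give (2R,5R)-2-methyl-5-[(2S)-2-methyl-5-oxooxolan-2-yl]oxolane-2-carbaldehyde F5. Wittig methoxymethylenation (MeOCH2PPh3Cl, KHMDS, THF, −78 → 0 °C) would give (5S)-5-[(2R,5R)-5-(2-methoxyethenyl)-5-methyloxolan-2-yl]-5-methyloxolan-2-one F6 as an E/Z mixture, and mild aqueous acid (HCl, THF) would hydrolyse it to 24.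

2. Step 10. The hindered alkoxide may add more slowly than the base isomerises the acetylenic sulfone to its allene and expels silanolate, or the alkoxide may translactonise before it adds. The fallback replaces alkyne hydroalkoxylation by exchange on a preformed enol ether; it sets out from 17 and 11 and returns at 18. Methanol would be added to 17 (NaOMe cat., MeOH, 0 °C) to give tert-butyl{[(3E)-3-methoxy-4-(phenylsulfonyl)but-3-en-1-yl]oxy}dimethylsilane F7. Alcohol 11 would then be introduced by acid-catalysed vinylogous transetherification (PPTS cat., toluene, 80 °C, 5 Å molecular sieves to remove methanol), giving 18 without the carbinol ever being an alkoxide.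

3. Step 22. The allylbarium reagent may lose α-regioselectivity or alkene geometry if it warms, excess reagent may attack the lactone, or enolisation of the β-alkoxy aldehyde may open the oxolane. The fallback fixes the regiochemistry with a sulfone-stabilised allyl anion; it sets out from 33 and 24 and returns at 36. Chloride 33 with PhSO2Na (DMF, rt) would give 3-[(3E)-4-methyl-5-(phenylsulfonyl)pent-3-en-1-yl]furan F8. Its lithio derivative (n-BuLi, THF, −78 °C) should add through the sulfonyl-bearing carbon to 24, giving (5S)-5-{(2R,5R)-5-[(4E)-7-(furan-3-yl)-2-hydroxy-4-methyl-3-(phenylsulfonyl)hept-4-en-1-yl]-5-methyloxolan-2-yl}-5-methyloxolan-2-one F9 as a diastereomer mixture. Dess–Martin oxidation would give (5S)-5-{(2R,5R)-5-[(4E)-7-(furan-3-yl)-4-methyl-2-oxo-3-(phenylsulfonyl)hept-4-en-1-yl]-5-methyloxolan-2-yl}-5-methyloxolan-2-one F10. Reductive cleavage of the α-sulfonyl ketone (SmI2, THF–MeOH, −78 °C), with α-protonation of the resulting enolate, would give 36.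

Further compounds

F1 | step 13 | (5S)-5-[(1R)-1,3-dihydroxypropyl]-5-methyloxolan-2-one | OCC[C@@H](O)[C@]1(C)CCC(=O)O1
F2 | step 13 | (5S)-5-[(1R)-1-hydroxy-3-iodopropyl]-5-methyloxolan-2-one | ICC[C@@H](O)[C@]1(C)CCC(=O)O1
F3 | step 13 | (5S)-5-[(1R)-1-hydroxy-4-methylpent-4-en-1-yl]-5-methyloxolan-2-one | CC(=C)CC[C@@H](O)[C@]1(C)CCC(=O)O1
F4 | step 13 | (5S)-5-[(2R,5R)-5-(hydroxymethyl)-5-methyloxolan-2-yl]-5-methyloxolan-2-one | OC[C@@]1(C)CC[C@H]([C@]2(C)CCC(=O)O2)O1
F5 | step 13 | (2R,5R)-2-methyl-5-[(2S)-2-methyl-5-oxooxolan-2-yl]oxolane-2-carbaldehyde | O=C[C@@]1(C)CC[C@H]([C@]2(C)CCC(=O)O2)O1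
F6 | step 13 | (5S)-5-[(2R,5R)-5-(2-methoxyethenyl)-5-methyloxolan-2-yl]-5-methyloxolan-2-one (E/Z mixture) | COC=C[C@@]1(C)CC[C@H]([C@]2(C)CCC(=O)O2)O1
F7 | step 10 | tert-butyl{[(3E)-3-methoxy-4-(phenylsulfonyl)but-3-en-1-yl]oxy}dimethylsilane | CO/C(CCO[Si](C)(C)C(C)(C)C)=C/S(=O)(=O)c1ccccc1
F8 | step 22 | 3-[(3E)-4-methyl-5-(phenylsulfonyl)pent-3-en-1-yl]furan | C/C(CS(=O)(=O)c1ccccc1)=C\CCc1ccoc1
F9 | step 22 | (5S)-5-{(2R,5R)-5-[(4E)-7-(furan-3-yl)-2-hydroxy-4-methyl-3-(phenylsulfonyl)hept-4-en-1-yl]-5-methyloxolan-2-yl}-5-methyloxolan-2-one (diastereomer mixture in the side chain) | C/C(=C\CCc1ccoc1)C(C(O)C[C@@]1(C)CC[C@H]([C@]2(C)CCC(=O)O2)O1)S(=O)(=O)c1ccccc1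
F10 | step 22 | (5S)-5-{(2R,5R)-5-[(4E)-7-(furan-3-yl)-4-methyl-2-oxo-3-(phenylsulfonyl)hept-4-en-1-yl]-5-methyloxolan-2-yl}-5-methyloxolan-2-one (both epimers at the sulfonyl carbon) | C/C(=C\CCc1ccoc1)C(C(=O)C[C@@]1(C)CC[C@H]([C@]2(C)CCC(=O)O2)O1)S(=O)(=O)c1ccccc1
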